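## Structural features

The target is a flavone: benzene ring A is fused to the 4-pyranone ring C (O1, C2, C3, C4=O, C4a, C8a), and the unsubstituted phenyl ring B sits on C2. Ring A carries a methoxy group on C5, a free hydroxyl on C7 and, on C8, carbon C2' of an N-methylpiperidine (piperidine atoms primed). C2' is the only stereocentre. With the ranking N1' > C8 > C3' > H it is R, and because this ranking is the same in every 2-arylpiperidine of the route, the descriptor never changes. C2' is benzylic, bound to nitrogen, flanked by two ring oxygens (O7 on C7 and O1 on C8a) and para to the C5 methoxy group. The C2'–N1' bond can therefore ionise with help from an ortho oxygen, which is the main threat to configuration once it is set. Other fragile points are the C2=C3–C4=O unit of ring C (hydride, hot alkali), the C5 methyl ether (strong Lewis acids) and the free positions of the electron-rich ring A, which are readily attacked by one-carbon electrophiles. The real difficulty is not the flavone but creating and keeping a single aminated benzylic stereocentre beside a doubly ortho-substituted, trioxygenated arene. The key step turns this lability into the method: in the array O7–C7–C8–C2' (or its twin O8a–C8a–C8–C2') loss of a leaving group from C2' gives a planar ortho-quinone methide. Before ring C exists the two ortho oxygens and the two free ring positions are equivalent, so it does not matter which one is used.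

## Logic of the disconnections

**16 to 13 and 14 (through 15).** The bonds O1–C2 and C2–C3 are cut. Ring C holds no stereocentre and is the part most sensitive to hydride and base, so it is built last. This removes rings B and C and leaves a ring-A methyl ketone. The forward step must acylate the ketone enolate at carbon in the presence of two phenoxides. It must then close the ring in acid, where only the hydroxyl lying between the acyl group and C8 can reach the new carbonyl, so regiochemistry is automatic. C2' has to survive strong base and warm acid; it is not acidic, and in acid its nitrogen is protonated and a poor leaving group.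

**13 to 12.** The aryl–acetyl bond C4a–C4 is cut. In 12 the two unsubstituted ring positions are related by the local twofold axis through C8 and C5, so acylation at either gives the same ketone and no directing or blocking group is needed. The forward step must stop at monoacylation and must not ionise C2'–N1'.

**12 to 11.** No skeletal bond is cut: the N-methyl carbon of 12 is the carbamate carbonyl carbon of 11. The carbamate is needed on nitrogen for the key step (non-basic, an N–H to bind the catalyst), and hydride converts it directly into the methyl group. This avoids a deprotection and a reductive methylation with formaldehyde, which ring A would not tolerate. The demand is one of order: the hydride must be used before any carbonyl is placed on ring A.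

**11 to 9 (through 10).** The N1'–C2' bond is cut; this is the strategic step. The stereocentre and the piperidine ring are traded for a racemic secondary alcohol on an open chain, and both enantiomers of 9 are funnelled through planar 10. The design of 9 follows from what the forward step needs:
- Both ortho hydroxyls are free, so either can assist ionisation and both lead to the same intermediate, and 11 keeps the symmetry used two steps later.
- Nitrogen is a neutral N–H carbamate that a chiral Brønsted acid can hold by hydrogen bonding.
- The triol is so easily ionised that it must never meet silica or stray acid. It is therefore generated under basic conditions and used crude.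

**9 to 6 (through 7 and 8).** The C2'–OH bond is traced back to a ketone, which is the stable, storable form of the precursor; no stereocontrol is wanted. A ketone chelated by two ortho phenols is a poor hydride acceptor once deprotonated, and its reduction product tends to lose the benzylic oxygen. The phenols are therefore masked in the flask as silyl ethers during hydride delivery and unmasked cold with base.

**6 to 5.** The O–CH2 bonds of two acetal protecting groups are cut. They serve only to direct the metalation and are removed at the ketone stage on purpose: here the acyl group deactivates ring A towards the liberated one-carbon electrophile and C2' carries no leaving group. The step needs a Lewis acid mild enough for the carbamate and a scavenger for the acetal carbon.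

**5 to 2 and 3 (through 4).** The C8–C2' bond is cut. One step joins ring A to the whole five-carbon aminated chain, with the oxidation level at C2' that the next steps need. The demands are metalation between the two acetal oxygens rather than next to the methoxy group, and a single addition to the imide-like ring carbonyl of 3.

**2 to 1.** The two phenol O–C bonds are cut; protection turns the phenols into the pair of directing groups that fixes the site of metalation.

## Other disconnections considered

**Alternative 1: both flanking oxygens by directed C–H oxidation.**
- Cut: the C7–O and C8a–O bonds; the piperidine is carried as a pyridine.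
- Forward key step: 2-(4-methoxyphenyl)pyridine A1 would be acetoxylated twice with Pd(OAc)2 and PhI(OAc)2 to the diacetate A2. The pyridine nitrogen directs cyclopalladation to each ortho C–H, and oxidation to tetravalent palladium is followed by C–O reductive elimination. N-methylation to the pyridinium salt A3, asymmetric hydrogenation (for instance [Ir(cod)Cl]2 with the required SynPhos enantiomer) and acetate cleavage would converge on 12.
- In favour: very short, no protecting groups, and the N-methyl group arrives without hydride. The ligand-directed acetoxylation is established chemistry, and on this point it is the better of the two plans, since the chosen key step is not. The symmetric diacetate keeps the same local symmetry (equal).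
- Against: the second acetoxylation has to proceed on a biaryl already twisted by the first acetate, and the anisole ring is exposed to the hypervalent iodine oxidant. The stereocentre would come from hydrogenating a pyridinium ring bearing a 2,6-disubstituted aryl group. Such hydrogenations are best documented for N-benzyl salts with unhindered aryl groups, so an N-methyl, doubly ortho-substituted case is a weak point, and a benzyl detour would cost steps.
- Comparison: it is better on step count (about four steps to 12 against six) and on precedent for its key step. It is weaker where it matters most, because stereocontrol is deferred to a later step on an unfavourable substrate, whereas the chosen plan sets C2' in the key step itself.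

**Alternative 2: sulfamidate-tethered cyclic imine.**
- Cut: C2'–C3' and N1'–C6', the piperidine being annulated onto a C2'=N1' bond held in a ring through one ortho oxygen.
- Forward key step: the cyclic N-sulfonyl imine A4 and methyl vinyl ketone A5, activated as a 2-aminodiene by 9-amino-9-deoxy-epi-quinidine, would undergo a Mannich addition and then an aza-Michael closure to the tricyclic piperidinone A6.
- In favour: the enantioselective step has close precedent on salicylaldehyde-derived cyclic sulfonyl imines, where the ring fixes the imine geometry; here it is the better plan. It also forms two bonds and the ring in one operation, which is better in bond count.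
- Against: A6 carries a C4' ketone that the target lacks, a sulfamidate that must be cleaved, and no N-methyl group, so three or four corrective steps follow. The imine carbon of A4 is flanked by an ortho methoxymethoxy group, which should slow the Mannich step. The two ring-A oxygens have to be differentiated from the start, which the target does not require.
- Comparison: structurally it uses the same ortho oxygen, but as a covalent tether rather than as an electron donor. Mechanistically it is the safer asymmetric step. In step economy it is clearly longer, and once the sulfamidate is opened C2' is exactly as labile as in the chosen route (equal).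

**Alternative 3: ring A grown on D-pipecolate.**
- Cut: C8–C8a and C6–C7, with C4a–C8a re-formed; the piperidine and its configuration come from the chiral pool.
- Forward key step: the ester A7 would be homologated to the siloxyalkyne A8. Heating A8 with 3-methoxycyclobutenone A9 should give the phenol A10 by vinylketene formation, [2+2] cycloaddition, four-electron ring opening and six-electron closure. Desilylation of A10 gives 11.
- In favour: the absolute configuration is bought, no asymmetric catalysis is needed, and the regiochemistry of the benzannulation is predictable; on certainty of the stereochemical outcome it is the better plan. It reaches 11 in about four steps from A7, equal to or slightly better than the five steps of the chosen route.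
- Against: the stereocentre of A7 is alpha to an ester and a carbamate and must survive the strongly basic ynolate chemistry, where deprotonation at C2' would racemise it. A8 is alpha-branched and crowded for the [2+2] step, and A9 is a sensitive, uncommon reagent. The differentiated phenols of A10 bring no benefit and cost a desilylation.
- Comparison: the pericyclic cascade is mechanistically well understood, whereas the chosen key step is unprecedented, a point for the alternative. The chosen plan starts from cheaper materials and never exposes a formed stereocentre to strong base, and the two meet at the same compound 11.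

Key step: step 5

Assumption: which antipode of the phosphoric acid delivers the R product cannot be predicted with confidence; it is to be chosen by trial.

## Route

Step 1
Reactants: 1 5-methoxyresorcinol
Product: 2 1-methoxy-3,5-bis(methoxymethoxy)benzene
Conditions: MOMCl (2.6 equiv), i-Pr2NEt (3 equiv), CH2Cl2, 0 °C to rt
Reagents that add atoms: chloromethyl methyl ether, COCCl
Why: O-alkylation of both phenols to the bis-acetal; the two methoxymethyl ethers are the directing groups for the metalation in step 2.

Step 2
Reactants: 2 1-methoxy-3,5-bis(methoxymethoxy)benzene; 3 tert-butyl 2-oxopiperidine-1-carboxylate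
Product: 5 tert-butyl {5-[4-methoxy-2,6-bis(methoxymethoxy)phenyl]-5-oxopentyl}carbamate, via aryllithium 4 (not isolated)
Conditions: n-BuLi (1.1 equiv), THF, 0 °C; added to 3 (1.2 equiv), THF, −78 °C; aq. NH4Cl
Reagents that add atoms: none
Why: Directed ortho-metalation at the position flanked by both acetal oxygens (two cooperating directors outweigh the methoxy group), then addition to the activated ring carbonyl of the N-acyl lactam and ring opening to the amino ketone. The carbamate anion formed on opening and the two ortho substituents of the new aryl ketone should prevent a second addition.

Step 3
Reactants: 5 tert-butyl {5-[4-methoxy-2,6-bis(methoxymethoxy)phenyl]-5-oxopentyl}carbamate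
Product: 6 tert-butyl [5-(2,6-dihydroxy-4-methoxyphenyl)-5-oxopentyl]carbamate
Conditions: MgBr2·OEt2 (6 equiv), n-BuSH (6 equiv), Et2O/CH2Cl2, 0 °C to rt
Reagents that add atoms: none
Why: Lewis acid-mediated acetal cleavage in which the thiol captures the methoxymethyl unit as a thioacetal, so that it cannot alkylate ring A. The conditions are mild enough to spare the tert-butyl carbamate, and the ketone deactivates the ring at this stage.

Step 4
Reactants: 6 tert-butyl [5-(2,6-dihydroxy-4-methoxyphenyl)-5-oxopentyl]carbamate
Product: 9 racemic tert-butyl [5-(2,6-dihydroxy-4-methoxyphenyl)-5-hydroxypentyl]carbamate, via bis(trimethylsilyl) ether 7 (not isolated), via silylated carbinol 8 (not isolated)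
Conditions: Me3SiN=C(Me)OSiMe3 (3 equiv), THF, 40 °C; LiBH4 (2 equiv), 0 °C; K2CO3, MeOH, 0 °C; pH 7 buffer; crude product used at once
Reagents that add atoms: none
Why: Transient O-silylation removes the phenoxide deactivation of the chelated ketone and the phenoxide-driven loss of the benzylic oxygen, so that borohydride reduction should stop at the carbinol. Cold basic methanolysis then frees the phenols without acid, and the alcohol is formed racemic, as the next step requires.

Step 5
Reactants: 9 racemic tert-butyl [5-(2,6-dihydroxy-4-methoxyphenyl)-5-hydroxypentyl]carbamate
Product: 11 tert-butyl (2R)-2-(2,6-dihydroxy-4-methoxyphenyl)piperidine-1-carboxylate, via ortho-quinone methide 10 (not isolated)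
Conditions: 3,3'-bis(2,4,6-triisopropylphenyl)-1,1'-binaphthyl-2,2'-diyl hydrogen phosphate (10 mol %, the one antipode that delivers the R product), 5 Å MS, toluene/CH2Cl2 (4:1), 0.01 M, slow addition of 9, −40 °C; Et3N quench
Reagents that add atoms: none
Why: Proposed new method: the phosphoric acid protonates the C2' hydroxyl of 9 and an ortho phenol pushes water out, so that both enantiomers of 9 converge on the planar ortho-quinone methide 10, held as a hydrogen-bonded ion pair by the chiral phosphate (a stereoablative, dynamic process). The phosphoryl oxygen at the same time binds the carbamate N–H, and nitrogen adds to C2' in an intramolecular aza-Michael addition, the ring closing in the 6-exo-trig mode onto the exocyclic C8=C2' bond with re-aromatisation of ring A as the driving force. The closest known reaction type is the chiral phosphoric acid-catalysed conjugate addition of external nucleophiles to ortho-quinone methides generated from ortho-hydroxybenzyl alcohols; capture by a tethered carbamate to close a 2-arylpiperidine on an alkyl-substituted, trioxygenated system has no direct counterpart. The C2' stereocentre is set by the catalyst alone, whose 2,4,6-triisopropylphenyl walls should leave one face of bound 10 open to the tethered nitrogen. Enantiofacial selectivity therefore requires that the catalysed path outrun uncatalysed ionisation, which the low temperature, the weakly polar medium and the exclusion of other acids are meant to secure. Chemoselectivity rests on ring size (nitrogen closes a six-membered ring, the carbamate oxygen would close an eight-membered one) and on high dilution with slow addition, which disfavours attack of ring A of a second molecule on 10. The two equivalent ortho hydroxyls mean that ionisation from either side leads to the same intermediate, and proton loss from C3' to a 2-vinylphenol is reversible under the acid and returns to 10. The tert-butyl carbamate is a poor leaving group, so 11 should not re-ionise at this temperature.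

Step 6
Reactants: 11 tert-butyl (2R)-2-(2,6-dihydroxy-4-methoxyphenyl)piperidine-1-carboxylate
Product: 12 5-methoxy-2-[(2R)-1-methylpiperidin-2-yl]benzene-1,3-diol
Conditions: LiAlH4 (6 equiv), THF, reflux; aq. potassium sodium tartrate, pH 8
Reagents that add atoms: none
Why: Hydride reduction of the carbamate to the N-methyl amine, the carbonyl carbon becoming the methyl group and tert-butoxide being lost; the phenols are inert as aluminium phenoxides. C2' is not acidic and nitrogen is not expelled under these basic conditions, so the configuration should be retained.

Step 7
Reactants: 12 5-methoxy-2-[(2R)-1-methylpiperidin-2-yl]benzene-1,3-diol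
Product: 13 1-{2,4-dihydroxy-6-methoxy-3-[(2R)-1-methylpiperidin-2-yl]phenyl}ethan-1-one
Conditions: AcOH (1.5 equiv), BF3·OEt2, 65 °C; aq. NaOAc, MeOH, 50 °C
Reagents that add atoms: acetic acid, CC(=O)O
Why: BF3-mediated Friedel–Crafts (Fries-type) C-acetylation of a resorcinol; the two open ring positions are equivalent, so one regioisomer results, and the chelated ketone deactivates the ring against a second acylation. Nitrogen is tied up as its BF3 adduct, a poor leaving group, which should protect C2'.

Step 8
Reactants: 13 1-{2,4-dihydroxy-6-methoxy-3-[(2R)-1-methylpiperidin-2-yl]phenyl}ethan-1-one; 14 benzoyl chloride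
Product: 16 7-hydroxy-5-methoxy-8-[(2R)-1-methylpiperidin-2-yl]-2-phenyl-4H-chromen-4-one, via 1,3-diketone 15 (not isolated)
Conditions: LiN(SiMe3)2 (4.2 equiv), THF, −78 to −10 °C; 14 (1.05 equiv), −78 °C to rt; AcOH, evaporate; AcOH, H2SO4, 80 °C; NaHCO3 to pH 8
Reagents that add atoms: none
Why: Claisen-type C-benzoylation of the lithium enolate of the fully deprotonated ortho-hydroxyacetophenone (the one-flask form of the Baker–Venkataraman route), then acid-catalysed cyclodehydration. Only the hydroxyl between the acyl group and C8 can reach the new carbonyl, so the pyranone forms with O1 next to C8, and C2' is touched by neither the base nor the acid.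

## Compound list

1 | 5-methoxyresorcinol (5-methoxybenzene-1,3-diol) | COc1cc(O)cc(O)c1 | starting material
2 | 1-methoxy-3,5-bis(methoxymethoxy)benzene | COCOc1cc(OC)cc(OCOC)c1 | intermediate
3 | tert-butyl 2-oxopiperidine-1-carboxylate | O=C1CCCCN1C(=O)OC(C)(C)C | starting material
4 | [4-methoxy-2,6-bis(methoxymethoxy)phenyl]lithium | [Li]c1c(OCOC)cc(OC)cc1OCOC | intermediate
5 | tert-butyl {5-[4-methoxy-2,6-bis(methoxymethoxy)phenyl]-5-oxopentyl}carbamate | COCOc1cc(OC)cc(OCOC)c1C(=O)CCCCNC(=O)OC(C)(C)C | intermediate
6 | tert-butyl [5-(2,6-dihydroxy-4-methoxyphenyl)-5-oxopentyl]carbamate | COc1cc(O)c(C(=O)CCCCNC(=O)OC(C)(C)C)c(O)c1 | intermediate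
7 | tert-butyl (5-{4-methoxy-2,6-bis[(trimethylsilyl)oxy]phenyl}-5-oxopentyl)carbamate | COc1cc(O[Si](C)(C)C)c(C(=O)CCCCNC(=O)OC(C)(C)C)c(O[Si](C)(C)C)c1 | intermediate
8 | racemic tert-butyl (5-hydroxy-5-{4-methoxy-2,6-bis[(trimethylsilyl)oxy]phenyl}pentyl)carbamate | COc1cc(O[Si](C)(C)C)c(C(O)CCCCNC(=O)OC(C)(C)C)c(O[Si](C)(C)C)c1 | intermediate
9 | racemic tert-butyl [5-(2,6-dihydroxy-4-methoxyphenyl)-5-hydroxypentyl]carbamate | COc1cc(O)c(C(O)CCCCNC(=O)OC(C)(C)C)c(O)c1 | intermediate
10 | tert-butyl [5-(2-hydroxy-4-methoxy-6-oxocyclohexa-2,4-dien-1-ylidene)pentyl]carbamate (ortho-quinone methide) | COC1=CC(=O)C(=CCCCCNC(=O)OC(C)(C)C)C(O)=C1 | intermediate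
11 | tert-butyl (2R)-2-(2,6-dihydroxy-4-methoxyphenyl)piperidine-1-carboxylate | COc1cc(O)c([C@H]2CCCCN2C(=O)OC(C)(C)C)c(O)c1 | intermediate
12 | 5-methoxy-2-[(2R)-1-methylpiperidin-2-yl]benzene-1,3-diol | COc1cc(O)c([C@H]2CCCCN2C)c(O)c1 | intermediate
13 | 1-{2,4-dihydroxy-6-methoxy-3-[(2R)-1-methylpiperidin-2-yl]phenyl}ethan-1-one | COc1cc(O)c([C@H]2CCCCN2C)c(O)c1C(C)=O | intermediate
14 | benzoyl chloride | O=C(Cl)c1ccccc1 | starting material
15 | 1-{2,4-dihydroxy-6-methoxy-3-[(2R)-1-methylpiperidin-2-yl]phenyl}-3-phenylpropane-1,3-dione | COc1cc(O)c([C@H]2CCCCN2C)c(O)c1C(=O)CC(=O)c1ccccc1 | intermediate
16 | 7-hydroxy-5-methoxy-8-[(2R)-1-methylpiperidin-2-yl]-2-phenyl-4H-chromen-4-one | COc1cc(O)c([C@H]2CCCCN2C)c2oc(-c3ccccc3)cc(=O)c12 | target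

## Step count and least certain steps

Total step count: 8. Longest linear sequence: 8 steps, from 1 to 16.

**Step 5 (key step, new method).** The most likely failure is poor facial selectivity, because uncatalysed ionisation of the very electron-rich benzylic alcohol competes with the catalyst-bound path. Oligomerisation by intermolecular attack of ring A on the quinone methide is the second risk. The fallback gives up catalytic control and uses known chemistry. Starting from 9, ring closure with an achiral acid, (PhO)2P(O)OH in CH2Cl2 at rt, is an ordinary acid-promoted benzylic amidation and should give racemic tert-butyl 2-(2,6-dihydroxy-4-methoxyphenyl)piperidine-1-carboxylate F1. Preparative chromatography on a chiral stationary phase then separates the R enantiomer, which is 11 and rejoins the route there, from tert-butyl (2S)-2-(2,6-dihydroxy-4-methoxyphenyl)piperidine-1-carboxylate F2, which is set aside.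

**Step 4.** Incomplete silylation would leave a phenoxide-deactivated ketone. Elimination of the benzylic oxygen followed by a second hydride delivery would over-reduce, and the triol may ionise during isolation. The fallback replaces the in-flask masking by an isolable silyl relay. Starting from 6, silylation with t-BuMe2SiCl and imidazole in DMF should give tert-butyl (5-{2,6-bis[(tert-butyldimethylsilyl)oxy]-4-methoxyphenyl}-5-oxopentyl)carbamate F3. Reduction with NaBH4 in MeOH/THF should give racemic tert-butyl (5-{2,6-bis[(tert-butyldimethylsilyl)oxy]-4-methoxyphenyl}-5-hydroxypentyl)carbamate F4, a stable, purifiable and storable form of the precursor. Buffered fluoride (Bu4NF, AcOH, THF, 0 °C) releases 9 immediately before step 5, where the route is rejoined.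

**Step 7.** Hot Lewis acid may erode the configuration at C2' through reversible C–N ionisation; acylation may stop at oxygen, or a second acyl group may enter. The fallback avoids Friedel–Crafts chemistry and the acetophenone altogether. Starting from 12, monoiodination at either equivalent ring position (N-iodosuccinimide, 1 equiv, MeCN, −20 °C) should give 4-iodo-5-methoxy-2-[(2R)-1-methylpiperidin-2-yl]benzene-1,3-diol F5. Carbonylative annulation of this ortho-iodophenol with phenylacetylene (PdCl2(PPh3)2, CO, Et2NH, 60 °C) builds ring C by acyl–alkyne coupling and 6-endo closure of the hydroxy ynone. It returns directly at 16 and bypasses step 8 as well.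

**Step 8.** O-benzoylation of the phenoxides may compete with C-acylation of the enolate, and cyclodehydration may be incomplete. The fallback is the stepwise Baker–Venkataraman sequence. Starting from 13, benzoyl chloride in pyridine should give 4-acetyl-5-methoxy-2-[(2R)-1-methylpiperidin-2-yl]-1,3-phenylene dibenzoate F6. KOH in pyridine at 50 °C shifts the ortho benzoyl group to carbon and should give 3-hydroxy-5-methoxy-2-[(2R)-1-methylpiperidin-2-yl]-4-(3-oxo-3-phenylpropanoyl)phenyl benzoate F7. AcOH with H2SO4 closes it to 5-methoxy-8-[(2R)-1-methylpiperidin-2-yl]-4-oxo-2-phenyl-4H-chromen-7-yl benzoate F8, and K2CO3 in MeOH cleaves the remaining benzoate to return at 16.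

## Further compounds

F1 | step 5 | racemic tert-butyl 2-(2,6-dihydroxy-4-methoxyphenyl)piperidine-1-carboxylate | COc1cc(O)c(C2CCCCN2C(=O)OC(C)(C)C)c(O)c1
F2 | step 5 | tert-butyl (2S)-2-(2,6-dihydroxy-4-methoxyphenyl)piperidine-1-carboxylate | COc1cc(O)c([C@@H]2CCCCN2C(=O)OC(C)(C)C)c(O)c1
F3 | step 4 | tert-butyl (5-{2,6-bis[(tert-butyldimethylsilyl)oxy]-4-methoxyphenyl}-5-oxopentyl)carbamate | COc1cc(O[Si](C)(C)C(C)(C)C)c(C(=O)CCCCNC(=O)OC(C)(C)C)c(O[Si](C)(C)C(C)(C)C)c1
F4 | step 4 | racemic tert-butyl (5-{2,6-bis[(tert-butyldimethylsilyl)oxy]-4-methoxyphenyl}-5-hydroxypentyl)carbamate | COc1cc(O[Si](C)(C)C(C)(C)C)c(C(O)CCCCNC(=O)OC(C)(C)C)c(O[Si](C)(C)C(C)(C)C)c1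
F5 | step 7 | 4-iodo-5-methoxy-2-[(2R)-1-methylpiperidin-2-yl]benzene-1,3-diol | COc1cc(O)c([C@H]2CCCCN2C)c(O)c1I
F6 | step 8 | 4-acetyl-5-methoxy-2-[(2R)-1-methylpiperidin-2-yl]-1,3-phenylene dibenzoate | COc1cc(OC(=O)c2ccccc2)c([C@H]2CCCCN2C)c(OC(=O)c2ccccc2)c1C(C)=O
F7 | step 8 | 3-hydroxy-5-methoxy-2-[(2R)-1-methylpiperidin-2-yl]-4-(3-oxo-3-phenylpropanoyl)phenyl benzoate | COc1cc(OC(=O)c2ccccc2)c([C@H]2CCCCN2C)c(O)c1C(=O)CC(=O)c1ccccc1
F8 | step 8 | 5-methoxy-8-[(2R)-1-methylpiperidin-2-yl]-4-oxo-2-phenyl-4H-chromen-7-yl benzoate | COc1cc(OC(=O)c2ccccc2)c([C@H]2CCCCN2C)c2oc(-c3ccccc3)cc(=O)c12
A1 | alternative 1 | 2-(4-methoxyphenyl)pyridine | COc1ccc(-c2ccccn2)cc1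
A2 | alternative 1 | 5-methoxy-2-(pyridin-2-yl)-1,3-phenylene diacetate | COc1cc(OC(C)=O)c(-c2ccccn2)c(OC(C)=O)c1
A3 | alternative 1 | 2-[2,6-bis(acetyloxy)-4-methoxyphenyl]-1-methylpyridin-1-ium iodide | COc1cc(OC(C)=O)c(-c2cccc[n+]2C)c(OC(C)=O)c1.[I-]
A4 | alternative 2 | 7-methoxy-5-(methoxymethoxy)-1,2,3-benzoxathiazine 2,2-dioxide | COCOc1cc(OC)cc2OS(=O)(=O)N=Cc12
A5 | alternative 2 | but-3-en-2-one (methyl vinyl ketone) | C=CC(C)=O
A6 | alternative 2 | (R)-configured tricyclic sulfamidate in which a piperidin-4-one is fused through N1' and C2' to the benzoxathiazine dioxide, with methoxy para and methoxymethoxy ortho to C2' | COCOc1cc(OC)cc2OS(=O)(=O)N3CCC(=O)C[C@@H]3c12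
A7 | alternative 3 | methyl (2R)-1-(tert-butoxycarbonyl)piperidine-2-carboxylate | COC(=O)[C@H]1CCCCN1C(=O)OC(C)(C)C
A8 | alternative 3 | tert-butyl (2R)-2-({[tri(propan-2-yl)silyl]oxy}ethynyl)piperidine-1-carboxylate | CC(C)[Si](OC#C[C@H]1CCCCN1C(=O)OC(C)(C)C)(C(C)C)C(C)C
A9 | alternative 3 | 3-methoxycyclobut-2-en-1-one | COC1=CC(=O)C1
A10 | alternative 3 | tert-butyl (2R)-2-(2-hydroxy-4-methoxy-6-{[tri(propan-2-yl)silyl]oxy}phenyl)piperidine-1-carboxylate | COc1cc(O)c([C@H]2CCCCN2C(=O)OC(C)(C)C)c(O[Si](C(C)C)(C(C)C)C(C)C)c1
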